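## Retrosynthetic overview
1. 22 ⇒ 21 (two Boc groups) ⇒ Suzuki cut of the indolyl–CH= bond, giving alkenyl chloride 20 and indol-5-ylboronate 10.
2. 20 ⇒ stereoinvertive palladium allyl–aryl coupling at the ring C1–indolyl bond, giving allylic carbonate 19 and a second equivalent of boronate 10.
3. 19 ⇒ enone 17 by reagent-controlled 1,2-reduction. 17 ⇒ new enantioselective palladium alpha-prime-chloroethenylation of the zinc enolate of 3,6-dimethylcyclohexenone 13 with (E)-1,2-dichloroethene 14, which sets the quaternary centre.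
4. 10 ⇒ palladium annulation of 4-bromo-2-iodoaniline 6 with 3,3-dimethylpent-4-enal 4 (Claisen product from prenol), then Boc protection and borylation.
5. Ring order: the benzene rings and the six-membered carbocycle are bought. The only ring made is the indole pyrrole ring (step 3, used twice), and no ring is closed after fragment union.

Assumption: the SMILES is read as (1R,6R), with the C1 indolyl and the C6 alkenyl group cis on the cyclohexene; for the chiral catalysts of steps 7 and 8 the named antipode stands for the one that delivers the drawn configuration.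

## Route

Step 1
Reactants: 1 3-methylbut-2-en-1-ol (prenol); 2 butyl vinyl ether
Product: 4 3,3-dimethylpent-4-enal, via prenyl vinyl ether 3 (not isolated)
Conditions: Pd(OAc)2 (1 mol %), 1,10-phenanthroline (1.2 mol %), neat 2 (6 equiv), 75 °C; then sealed tube, 135 °C; distil
Reagents that add atoms: none
Why: Palladium-catalysed vinyl ether exchange gives the allyl vinyl ether, whose thermal Claisen [3,3] rearrangement forms the C–C bond at the dimethyl-substituted terminus and so builds the reverse-prenyl quaternary carbon next to CH2CHO.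

Step 2
Reactants: 5 4-bromoaniline
Product: 6 4-bromo-2-iodoaniline
Conditions: N-iodosuccinimide (1.05 equiv), AcOH, rt
Reagents that add atoms: N-iodosuccinimide, O=C1CCC(=O)N1I
Why: This is an electrophilic aromatic iodination in which the para position is blocked by bromine, so the activating NH2 group directs iodine ortho.

Step 3
Reactants: 6 4-bromo-2-iodoaniline; 4 3,3-dimethylpent-4-enal
Product: 8 5-bromo-3-(2-methylbut-3-en-2-yl)-1H-indole, via enamine 7 (not isolated)
Conditions: Pd(OAc)2 (5 mol %), 1,4-diazabicyclo[2.2.2]octane (DABCO, 3 equiv), DMF, 85 °C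
Reagents that add atoms: none
Why: In this palladium-catalysed o-iodoaniline/aldehyde indole annulation, condensation gives the enamine, zerovalent palladium inserts selectively into the carbon–iodine bond (carbon–bromine is left), and intramolecular Heck-type closure with loss of HI gives the 3-substituted indole under non-acidic conditions that spare the reverse-prenyl group.

Step 4
Reactants: 8 5-bromo-3-(2-methylbut-3-en-2-yl)-1H-indole
Product: 9 tert-butyl 5-bromo-3-(2-methylbut-3-en-2-yl)indole-1-carboxylate
Conditions: Boc2O (1.2 equiv), 4-(dimethylamino)pyridine (10 mol %), MeCN, rt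
Reagents that add atoms: di-tert-butyl dicarbonate, CC(C)(C)OC(=O)OC(=O)OC(C)(C)C
Why: Nucleophile-catalysed N-acylation (carbamate protection) removes the acidic, nucleophilic N–H that would otherwise attack the allylpalladium species of step 10.

Step 5
Reactants: 9 tert-butyl 5-bromo-3-(2-methylbut-3-en-2-yl)indole-1-carboxylate
Product: 10 tert-butyl 3-(2-methylbut-3-en-2-yl)-5-(4,4,5,5-tetramethyl-1,3,2-dioxaborolan-2-yl)indole-1-carboxylate
Conditions: B2pin2 (1.1 equiv), PdCl2(dppf) (3 mol %), KOAc (3 equiv), 1,4-dioxane, 85 °C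
Reagents that add atoms: bis(pinacolato)diboron, CC1(C)OB(OC1(C)C)B1OC(C)(C)C(C)(C)O1
Why: This is a Miyaura borylation of the aryl bromide, in which KOAc is too weak a base to start Suzuki homocoupling and the hindered terminal alkene and the Boc group are inert.

Step 6
Reactants: 11 3-methylcyclohex-2-en-1-one
Product: 13 3,6-dimethylcyclohex-2-en-1-one (racemic), via lithium dienolate 12 (not isolated)
Conditions: LiN(iPr)2 (1.05 equiv), THF, −78 °C; MeI (1.2 equiv), −78 to 0 °C
Reagents that add atoms: iodomethane, CI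
Why: Kinetic deprotonation at the alpha-prime CH2 gives the cross-conjugated enolate, which is C-methylated (enolate alkylation), and the racemic centre formed here is erased again in step 7.

Step 7
Reactants: 13 3,6-dimethylcyclohex-2-en-1-one; 14 (E)-1,2-dichloroethene
Product: 17 (R)-6-[(E)-2-chloroethenyl]-3,6-dimethylcyclohex-2-en-1-one, via lithium enolate 15 (not isolated), via chlorozinc enolate 16 (not isolated)
Conditions: LiN(iPr)2 (1.05 equiv), THF, −78 °C; ZnCl2 (1.1 equiv), −78 to 0 °C; Pd2(dba)3 (2.5 mol %), (R)-DTBM-SEGPHOS (6 mol %), 14 (5 equiv), THF, 40 °C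
Reagents that add atoms: none
Why: Proposed new method: enantioselective palladium-catalysed alpha-prime-alkenylation of a fully substituted, cross-conjugated zinc enolate with (E)-1,2-dichloroethene as a chloroethenyl cation equivalent; zerovalent palladium inserts with retention into one activated C–Cl bond of 14, the weakly basic zinc enolate (fixed regiochemically by kinetic deprotonation, so it neither equilibrates to the extended dienolate nor dehydrochlorinates 14) transmetalates, and C–C reductive elimination from the C-bound divalent palladium enolate in the narrow pocket of the bulky bisphosphine should outrun beta-hydride elimination and set the (R) quaternary centre, while the product alkenyl chloride is far less reactive than 14 so coupling stops at the mono stage; the closest known reaction types are the asymmetric palladium-catalysed alpha-vinylation and alpha-arylation of alpha-methylcycloalkanone enolates and the selective mono-Negishi coupling of (E)-1,2-dichloroethene.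

Step 8
Reactants: 17 (R)-6-[(E)-2-chloroethenyl]-3,6-dimethylcyclohex-2-en-1-one
Product: 18 (1S,6R)-6-[(E)-2-chloroethenyl]-3,6-dimethylcyclohex-2-en-1-ol (OH trans to chloroethenyl, cis to the C6 methyl)
Conditions: (R)-Me-CBS oxazaborolidine [(3aR)-1-methyl-3,3-diphenyltetrahydro-3H-pyrrolo[1,2-c][1,3,2]oxazaborole, 20 mol %], catecholborane (1.8 equiv), toluene, −60 to −40 °C; aqueous NaOH work-up
Reagents that add atoms: none
Why: In this Corey–Bakshi–Shibata reduction the boron-bound ketone turns its fully substituted C6 flank away from the catalyst, so hydride adds 1,2 to the face cis to the chloroethenyl group under reagent control and gives the (1S) alcohol.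

Step 9
Reactants: 18 (1S,6R)-6-[(E)-2-chloroethenyl]-3,6-dimethylcyclohex-2-en-1-ol
Product: 19 (1S,6R)-6-[(E)-2-chloroethenyl]-3,6-dimethylcyclohex-2-en-1-yl methyl carbonate
Conditions: ClCO2Me (2 equiv), pyridine (4 equiv), 4-(dimethylamino)pyridine (10 mol %), CH2Cl2, 0 °C to rt
Reagents that add atoms: methyl chloroformate, COC(=O)Cl
Why: O-acylation proceeds with retention at carbon and gives a leaving group that releases its own base (methoxide) on ionisation.

Step 10
Reactants: 19 (1S,6R)-6-[(E)-2-chloroethenyl]-3,6-dimethylcyclohex-2-en-1-yl methyl carbonate; 10 indol-5-ylboronate (1.3 equiv)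
Product: 20 tert-butyl 5-{(1R,6S)-6-[(E)-2-chloroethenyl]-3,6-dimethylcyclohex-2-en-1-yl}-3-(2-methylbut-3-en-2-yl)indole-1-carboxylate (indolyl cis to chloroethenyl)
Conditions: Pd2(dba)3·CHCl3 (2.5 mol %), PPh3 (10 mol %), THF, 50 °C, no added base; concentrate and chromatograph
Reagents that add atoms: none
Why: In this stereospecific Suzuki-type allyl–aryl coupling, zerovalent palladium ionises the carbonate from the face anti to it, the methoxide left on palladium activates the boronate for transmetalation, and inner-sphere reductive elimination delivers the indolyl group from the palladium face to the secondary allyl terminus, so net inversion sets (1R) with the aryl cis to the chloroethenyl group, the trisubstituted alkene stays in place, and the alkenyl chloride is inert to this PPh3 catalyst.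

Step 11
Reactants: 20 alkenyl chloride; 10 indol-5-ylboronate (1.3 equiv)
Product: 21 di-tert-butyl bis-carbamate of the target, tert-butyl 5-[(E)-2-{(1R,2R)-2-[1-(tert-butoxycarbonyl)-3-(2-methylbut-3-en-2-yl)indol-5-yl]-1,4-dimethylcyclohex-3-en-1-yl}ethenyl]-3-(2-methylbut-3-en-2-yl)indole-1-carboxylate
Conditions: Pd(OAc)2 (4 mol %), SPhos (2-dicyclohexylphosphino-2′,6′-dimethoxybiphenyl, 8 mol %), K3PO4 (2.5 equiv), THF/H2O 10:1, 65 °C
Reagents that add atoms: none
Why: Suzuki–Miyaura coupling of the unactivated alkenyl chloride is enabled by the electron-rich biaryl phosphine, keeps the E geometry, and is much faster than Heck insertion into the hindered terminal alkenes.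

Step 12
Reactants: 21 bis-carbamate
Product: 22 target, 5-[(1R,6R)-3,6-dimethyl-6-{(E)-2-[3-(2-methylbut-3-en-2-yl)-1H-indol-5-yl]ethenyl}cyclohex-2-en-1-yl]-3-(2-methylbut-3-en-2-yl)-1H-indole
Conditions: K2CO3 (3 equiv), MeOH/THF 2:1, 55 °C
Reagents that add atoms: none
Why: Base-mediated methanolysis of the two indole carbamates (acyl transfer to methoxide) avoids acid, which would ionise or shift the reverse-prenyl groups, and it leaves both stereocentres and all alkenes untouched.

## Compound list
1 | 3-methylbut-2-en-1-ol (prenol) | CC(C)=CCO | starting material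
2 | butyl vinyl ether | C=COCCCC | starting material
3 | 1-(ethenyloxy)-3-methylbut-2-ene (prenyl vinyl ether) | CC(C)=CCOC=C | intermediate
4 | 3,3-dimethylpent-4-enal | C=CC(C)(C)CC=O | intermediate
5 | 4-bromoaniline | Nc1ccc(Br)cc1 | starting material
6 | 4-bromo-2-iodoaniline | Nc1ccc(Br)cc1I | intermediate
7 | (E)-N-(4-bromo-2-iodophenyl)-3,3-dimethylpenta-1,4-dien-1-amine | C=CC(C)(C)/C=C/Nc1ccc(Br)cc1I | intermediate
8 | 5-bromo-3-(2-methylbut-3-en-2-yl)-1H-indole | C=CC(C)(C)c1c[nH]c2ccc(Br)cc12 | intermediate
9 | tert-butyl 5-bromo-3-(2-methylbut-3-en-2-yl)indole-1-carboxylate | C=CC(C)(C)c1cn(C(=O)OC(C)(C)C)c2ccc(Br)cc12 | intermediate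
10 | tert-butyl 3-(2-methylbut-3-en-2-yl)-5-(4,4,5,5-tetramethyl-1,3,2-dioxaborolan-2-yl)indole-1-carboxylate | C=CC(C)(C)c1cn(C(=O)OC(C)(C)C)c2ccc(B3OC(C)(C)C(C)(C)O3)cc12 | intermediate
11 | 3-methylcyclohex-2-en-1-one | CC1=CC(=O)CCC1 | starting material
12 | lithium 5-methylcyclohexa-1,5-dien-1-olate | [Li]OC1=CCCC(C)=C1 | intermediate
13 | 3,6-dimethylcyclohex-2-en-1-one (racemic) | CC1=CC(=O)C(C)CC1 | intermediate
14 | (E)-1,2-dichloroethene | Cl/C=C/Cl | starting material
15 | lithium 2,5-dimethylcyclohexa-1,5-dien-1-olate | [Li]OC1=C(C)CCC(C)=C1 | intermediate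
16 | chlorozinc 2,5-dimethylcyclohexa-1,5-dien-1-olate | Cl[Zn]OC1=C(C)CCC(C)=C1 | intermediate
17 | (R)-6-[(E)-2-chloroethenyl]-3,6-dimethylcyclohex-2-en-1-one | Cl/C=C/[C@@]1(C)CCC(C)=CC1=O | intermediate
18 | (1S,6R)-6-[(E)-2-chloroethenyl]-3,6-dimethylcyclohex-2-en-1-ol | Cl/C=C/[C@@]1(C)CCC(C)=C[C@@H]1O | intermediate
19 | (1S,6R)-6-[(E)-2-chloroethenyl]-3,6-dimethylcyclohex-2-en-1-yl methyl carbonate | Cl/C=C/[C@@]1(C)CCC(C)=C[C@@H]1OC(=O)OC | intermediate
20 | tert-butyl 5-{(1R,6S)-6-[(E)-2-chloroethenyl]-3,6-dimethylcyclohex-2-en-1-yl}-3-(2-methylbut-3-en-2-yl)indole-1-carboxylate | Cl/C=C/[C@@]1(C)CCC(C)=C[C@H]1c2ccc3c(c2)c(C(C)(C)C=C)cn3C(=O)OC(C)(C)C | intermediate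
21 | N,N′-di-Boc derivative of the target, (1R,6R) on the cyclohexene | C=CC(C)(C)c1cn(C(=O)OC(C)(C)C)c2ccc(/C=C/[C@@]3(C)CCC(C)=C[C@H]3c3ccc4c(c3)c(C(C)(C)C=C)cn4C(=O)OC(C)(C)C)cc12 | intermediate
22 | 5-[(1R,6R)-3,6-dimethyl-6-{(E)-2-[3-(2-methylbut-3-en-2-yl)-1H-indol-5-yl]ethenyl}cyclohex-2-en-1-yl]-3-(2-methylbut-3-en-2-yl)-1H-indole | C=CC(C)(C)c1c[nH]c2ccc(/C=C/[C@@]3(C)CCC(C)=C[C@H]3c3ccc4[nH]cc(C(C)(C)C=C)c4c3)cc12 | target

## Counts
- **Total step count:** 12.
- **Longest linear sequence:** 7 steps (6, 7, 8, 9, 10, 11, 12). The indole branch through steps 2, 3, 4, 5, 10, 11, 12 is equally long.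

## Three steps most likely to fail

**Step 7 (proposed new method).**
- Risks: insufficient enantioselectivity, beta-hydride elimination of the palladium enolate leading to 2,5-dimethylphenol, or slow zinc-to-palladium transfer.
- The fallback uses known chemistry, sets out from 13 and comes back at 17.
- 13 is O-acylated (LiN(SiMe3)2, allyl chloroformate, THF, −78 °C) to allyl 2,5-dimethylcyclohexa-1,5-dien-1-yl carbonate F1.
- Decarboxylative asymmetric allylic alkylation (Pd2(dba)3, (R)-t-Bu-PHOX, toluene, 25 °C) gives (R)-6-allyl-3,6-dimethylcyclohex-2-en-1-one F2.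
- Alkene isomerisation (RhCl3·3H2O, EtOH, 70 °C) gives (R)-3,6-dimethyl-6-[(E)-prop-1-en-1-yl]cyclohex-2-en-1-one F3.
- Selective ozonolysis of the electron-rich propenyl group (O3, pyridine, CH2Cl2, −78 °C; Me2S) gives (R)-1,4-dimethyl-2-oxocyclohex-3-ene-1-carbaldehyde F4.
- Takai chloro-olefination of the aldehyde (CrCl2, CHCl3, THF, 65 °C) returns 17.

**Step 10.**
- Risks: the reacting allyl terminus is neopentyl, so arylation at the methyl-bearing terminus, beta-hydride elimination to the cyclohexadiene, or facial scrambling of the allylpalladium species may compete.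
- The fallback reverses the polarity. It sets out from 19, uses bromide 9 as the aryl partner, and comes back at 20.
- Copper-catalysed gamma-selective anti-SN2′ borylation (CuCl, 1,3-dimesitylimidazolium chloride, NaOMe, B2pin2, THF, 0 °C) puts boron on the methyl-bearing carbon, on the face opposite the carbonate. This gives 2-{(1S,4S)-4-[(E)-2-chloroethenyl]-1,4-dimethylcyclohex-2-en-1-yl}-4,4,5,5-tetramethyl-1,3,2-dioxaborolane F5.
- Gamma-selective Suzuki coupling of this tertiary allylboronate with 9 (Pd(OAc)2, PPh3, K3PO4, THF/H2O, 50 °C) proceeds by syn-SE2′ transmetalation. It returns the alkene to its place and forms the aryl bond on the boron face, cis to the chloroethenyl group, giving 20.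

**Step 8.**
- Risk: both carbonyl flanks are large, so the oxazaborolidine may discriminate poorly or react slowly.
- The fallback sets out from 17 and comes back at 18.
- Luche reduction (NaBH4, CeCl3·7H2O, MeOH, −20 °C) gives 18 together with its C1 epimer (1R,6R)-6-[(E)-2-chloroethenyl]-3,6-dimethylcyclohex-2-en-1-ol F6, and the two are separated by chromatography.
- The epimer is inverted by a Mitsunobu reaction (4-nitrobenzoic acid, PPh3, DIAD, toluene, 0 °C to rt) to (1S,6R)-6-[(E)-2-chloroethenyl]-3,6-dimethylcyclohex-2-en-1-yl 4-nitrobenzoate F7.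
- Methanolysis (K2CO3, MeOH, rt) then gives 18.

## Further compounds
F1 | step 7 | allyl 2,5-dimethylcyclohexa-1,5-dien-1-yl carbonate | C=CCOC(=O)OC1=C(C)CCC(C)=C1
F2 | step 7 | (R)-6-allyl-3,6-dimethylcyclohex-2-en-1-one | C=CC[C@@]1(C)CCC(C)=CC1=O
F3 | step 7 | (R)-3,6-dimethyl-6-[(E)-prop-1-en-1-yl]cyclohex-2-en-1-one | C/C=C/[C@@]1(C)CCC(C)=CC1=O
F4 | step 7 | (R)-1,4-dimethyl-2-oxocyclohex-3-ene-1-carbaldehyde | O=C[C@@]1(C)CCC(C)=CC1=O
F5 | step 10 | 2-{(1S,4S)-4-[(E)-2-chloroethenyl]-1,4-dimethylcyclohex-2-en-1-yl}-4,4,5,5-tetramethyl-1,3,2-dioxaborolane | Cl/C=C/[C@@]1(C)CC[C@@](C)(B2OC(C)(C)C(C)(C)O2)C=C1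
F6 | step 8 | (1R,6R)-6-[(E)-2-chloroethenyl]-3,6-dimethylcyclohex-2-en-1-ol | Cl/C=C/[C@@]1(C)CCC(C)=C[C@H]1O
F7 | step 8 | (1S,6R)-6-[(E)-2-chloroethenyl]-3,6-dimethylcyclohex-2-en-1-yl 4-nitrobenzoate | Cl/C=C/[C@@]1(C)CCC(C)=C[C@@H]1OC(=O)c2ccc(cc2)[N+](=O)[O-]
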